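**Assumption:** the target has no stereocentre and no stereogenic double bond, so "single enantiomer" means the achiral compound as drawn; compounds 1, 2, 5, 6 and 10 are taken as catalogue chemicals.

**Retrosynthetic overview**
1. Target ⇒ cleave the enol ester C–O bond: 3-(1,1-dimethylallyl)-4-hydroxy-6-phenyl-2-pyranone + 3-hydroxy-3-methylbutanoic acid (acylation last; C3 is then fully substituted, so no O→C acyl shift is possible).
2. Key C–C bond, pyranone C3 to the quaternary carbon: C3 is made electrophilic as an enolonium (phenyliodonium ylide of 4-hydroxy-6-phenyl-2-pyranone) and is attacked by prenyltrimethylsilane through its γ-carbon (SE2′), which gives the 1,1-dimethylallyl group directly.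
3. 4-Hydroxy-6-phenyl-2-pyranone ⇒ acetophenone trimethylsilyl enol ether + malonyl dichloride (C-acylation, then lactonisation).
4. Ring order: only one ring is built, the 2-pyranone, in step 1; the phenyl ring is bought.

**Route**

Step 1
Reactants: 1 trimethyl[(1-phenylethenyl)oxy]silane (acetophenone TMS enol ether); 2 malonyl dichloride
Product: 4 4-hydroxy-6-phenyl-2H-pyran-2-one, via 3,5-dioxo-5-phenylpentanoyl chloride 3 (not isolated)
Conditions: Et2O, −78 °C → rt, 12 h (HCl vented); product filtered and recrystallised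
Reagents that add atoms: none
Why: Effenberger-type pyranone synthesis: the silyl enol ether is C-acylated by the very electrophilic diacid chloride, and the enol oxygen of the resulting 1,3-diketone closes onto the second acid chloride to give the lactone, which tautomerises to the 4-hydroxy-2-pyranone.

Step 2
Reactants: 4 4-hydroxy-6-phenyl-2H-pyran-2-one; 5 (diacetoxyiodo)benzene; 6 trimethyl(3-methylbut-2-en-1-yl)silane (prenyltrimethylsilane)
Product: 9 4-hydroxy-3-(2-methylbut-3-en-2-yl)-6-phenyl-2H-pyran-2-one, via pyranone phenyliodonium ylide 7 (not isolated), via O-trimethylsilyl enol ether 8 (not isolated)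
Conditions: PhI(OAc)2 (1.05 eq), CH2Cl2, 0 °C → rt, 1 h, then AcOH stripped in vacuo (toluene chase); 6 (2 eq), TMSOTf (20 mol%), CH2Cl2, −78 → −20 °C; cold aq NaHCO3, then pH 4 buffer work-up
Reagents that add atoms: none
Why: Proposed new method: the acidic enol 4 exchanges both acetates of PhI(OAc)2 to give the stable iodonium ylide 7, and O-silylation by TMSOTf turns it into a β-silyloxy-alkenyl(phenyl)iodonium (an enolonium) whose C3 carries the hypernucleofuge PhI, so the allylsilane attacks C3 through its γ-carbon (SE2′, β-silyl cation), PhI leaves and loss of Me3Si+ regenerates TMSOTf, giving silyl ether 8 that is hydrolysed to 9 on work-up; the closest known reaction types are the enolonium α-allylation of ketone iodine(III) enolates with allyl- and prenylsilanes (γ-selective, quaternary carbons formed) and the Lewis-acid-promoted trapping of β-dicarbonyl iodonium ylides by alkenes and other π-nucleophiles.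

Step 3
Reactants: 9 4-hydroxy-3-(2-methylbut-3-en-2-yl)-6-phenyl-2H-pyran-2-one; 10 3-hydroxy-3-methylbutanoic acid
Product: 11 3-(2-methylbut-3-en-2-yl)-2-oxo-6-phenyl-2H-pyran-4-yl 3-hydroxy-3-methylbutanoate (target)
Conditions: DCC (1.2 eq), DMAP (10 mol%), 10 (1.2 eq), CH2Cl2, 0 °C → rt; filter, rapid chromatography on neutral silica
Reagents that add atoms: none
Why: Steglich esterification: the acyl-pyridinium is captured by the acidic pyranone enol(ate) at O4, the tertiary alcohol of 10 is too hindered to compete, and C3 is fully substituted so the O-acyl product cannot undergo the usual DMAP-induced O→C acyl migration.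

**Compound list**
1 | trimethyl[(1-phenylethenyl)oxy]silane | C=C(O[Si](C)(C)C)c1ccccc1 | starting material
2 | malonyl dichloride | O=C(Cl)CC(=O)Cl | starting material
3 | 3,5-dioxo-5-phenylpentanoyl chloride | O=C(Cl)CC(=O)CC(=O)c1ccccc1 | intermediate
4 | 4-hydroxy-6-phenyl-2H-pyran-2-one | O=c1cc(O)cc(-c2ccccc2)o1 | intermediate
5 | (diacetoxyiodo)benzene | CC(=O)OI(OC(C)=O)c1ccccc1 | starting material
6 | trimethyl(3-methylbut-2-en-1-yl)silane | CC(C)=CC[Si](C)(C)C | starting material
7 | 2-oxo-6-phenyl-3-(phenyliodonio)-2H-pyran-4-olate (iodonium ylide) | O=c1oc(-c2ccccc2)cc([O-])c1[I+]c1ccccc1 | intermediate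
8 | 3-(2-methylbut-3-en-2-yl)-6-phenyl-4-(trimethylsilyloxy)-2H-pyran-2-one | C=CC(C)(C)c1c(O[Si](C)(C)C)cc(-c2ccccc2)oc1=O | intermediate
9 | 4-hydroxy-3-(2-methylbut-3-en-2-yl)-6-phenyl-2H-pyran-2-one | C=CC(C)(C)c1c(O)cc(-c2ccccc2)oc1=O | intermediate
10 | 3-hydroxy-3-methylbutanoic acid | CC(C)(O)CC(=O)O | starting material
11 | 3-(2-methylbut-3-en-2-yl)-2-oxo-6-phenyl-2H-pyran-4-yl 3-hydroxy-3-methylbutanoate | C=CC(C)(C)c1c(OC(=O)CC(C)(C)O)cc(-c2ccccc2)oc1=O | target

**Total step count:** 3. **Longest linear sequence:** 3 steps (1 → 4 → 9 → 11).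

**Steps most likely to fail, with fallbacks**

Step 2 (highest risk). The β-silyl cation may be trapped by O4 in a [3+2] dihydrofuran annulation instead of losing silicon. Coupling through an allyl-iodane could give the linear prenyl isomer. Acid could also cyclise the enol of 9 onto its vinyl group. The fallback sets out from 4 and comes back at 9, keeping C3 electrophilic but as a metal carbenoid. Diazo transfer to 4 (4-acetamidobenzenesulfonyl azide, Et3N, MeCN, 0 °C) gives 3-diazo-6-phenyl-2H-pyran-2,4(3H)-dione F2. Rh2(OAc)4 (1 mol%) with excess prenyl bromide in CH2Cl2 forms the allyl bromonium ylide, whose [2,3]-sigmatropic shift necessarily delivers the dimethyl-substituted terminus to C3. This gives racemic 3-bromo-3-(2-methylbut-3-en-2-yl)-6-phenyl-2H-pyran-2,4(3H)-dione F3. Zinc dust in AcOH/THF at 0 °C removes the bromine and gives 9.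

Step 3. The enol OH is hindered and weakly nucleophilic, and the free β-hydroxy acid may self-condense or lactonise once activated. The fallback sets out from 10, is joined by 9, and comes back at 11. Acid 10 is bis-silylated (Et3SiCl, imidazole, DMF) to triethylsilyl 3-methyl-3-(triethylsilyloxy)butanoate F4. The silyl ester is converted under neutral conditions (oxalyl chloride, cat. DMF, CH2Cl2, 0 °C) into 3-methyl-3-(triethylsilyloxy)butanoyl chloride F5. This acylates 9 (Et3N, cat. DMAP, CH2Cl2, −20 °C) to give 3-(2-methylbut-3-en-2-yl)-2-oxo-6-phenyl-2H-pyran-4-yl 3-methyl-3-(triethylsilyloxy)butanoate F6. The silyl ether is removed with HF·pyridine in THF at 0 °C to give 11.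

Step 1. Malonyl dichloride can over-acylate or oligomerise, and HCl can desilylate 1 back to acetophenone. The fallback sets out from 1 and comes back at 4, building the chain stepwise. ZnCl2-promoted C-acylation of 1 with methyl 3-chloro-3-oxopropanoate (CH2Cl2/Et2O, 0 °C → rt) gives methyl 3,5-dioxo-5-phenylpentanoate F1. This is lactonised separately (DBU, toluene, reflux, then acidification) to 4.

**Further compounds**
F1 | step 1 | methyl 3,5-dioxo-5-phenylpentanoate | COC(=O)CC(=O)CC(=O)c1ccccc1
F2 | step 2 | 3-diazo-6-phenyl-2H-pyran-2,4(3H)-dione | [N-]=[N+]=C1C(=O)C=C(c2ccccc2)OC1=O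
F3 | step 2 | 3-bromo-3-(2-methylbut-3-en-2-yl)-6-phenyl-2H-pyran-2,4(3H)-dione (racemic) | C=CC(C)(C)C1(Br)C(=O)C=C(c2ccccc2)OC1=O
F4 | step 3 | triethylsilyl 3-methyl-3-(triethylsilyloxy)butanoate | CC[Si](CC)(CC)OC(=O)CC(C)(C)O[Si](CC)(CC)CC
F5 | step 3 | 3-methyl-3-(triethylsilyloxy)butanoyl chloride | CC[Si](CC)(CC)OC(C)(C)CC(=O)Cl
F6 | step 3 | 3-(2-methylbut-3-en-2-yl)-2-oxo-6-phenyl-2H-pyran-4-yl 3-methyl-3-(triethylsilyloxy)butanoate | C=CC(C)(C)c1c(OC(=O)CC(C)(C)O[Si](CC)(CC)CC)cc(-c2ccccc2)oc1=O
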